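**Retrosynthetic overview**

1. Acerosin comes from methanolysis of its 7,3′-di-O-pivalate, whose C5 hydroxyl is installed by C4=O-directed Ru-catalysed hydroxylation of the last A-ring C–H of a 7-pivaloyloxy-6,8-dimethoxyflavone.
2. That flavone is disconnected at O1–C8a of ring C, the only ring formed in the route: anodic dehydrogenative C–H/O–H coupling of a 1,3-diaryl-1,3-diketone.
3. Feature used: cutting O1–C8a leaves a 3,5-dimethoxy-4-acyloxybenzoyl A ring whose two ortho C–H carbons (future C8a and C5) are symmetry-equivalent, each ortho to one OMe and para to the other. One takes O1 at the anode, the other takes the C5 hydroxyl.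
4. The diketone comes from C2–C3 bond formation: acylation of the enolate of O-pivaloyl acetosyringone with O-pivaloyl isovanilloyl chloride. Rings A and B are bought.
5. Protecting groups: O7 is carried as a pivalate like O3′, not as a benzyl ether, because a benzyl aryl ether would be at risk at the anode and in hot TFA/TFAA with iodine(III). Both esters leave in one final step.

Key step: step 5

Remark: the target has no stereogenic element, so "single enantiomer" requires no stereocontrol anywhere in the route.

**Route**

Step 1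
Reactants: 1 acetosyringone [1-(4-hydroxy-3,5-dimethoxyphenyl)ethan-1-one]; 2 pivaloyl chloride
Product: 3 4-acetyl-2,6-dimethoxyphenyl pivalate
Conditions: PivCl (1.3 equiv), Et3N (1.5 equiv), DMAP (10 mol %), CH2Cl2, 0 °C → rt
Reagents that add atoms: none
Why: DMAP-catalysed O-acylation of a phenol made more acidic by the para acetyl group should give the hindered aryl pivalate, which has no α-hydrogen and should resist the later base, anode and acid.

Step 2
Reactants: 4 isovanillic acid (3-hydroxy-4-methoxybenzoic acid); 2 pivaloyl chloride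
Product: 5 4-methoxy-3-(pivaloyloxy)benzoic acid
Conditions: NaOH (2.2 equiv), H2O/THF, 0 °C; PivCl (1.1 equiv); then 1 M HCl to pH 2
Reagents that add atoms: none
Why: Schotten–Baumann acylation, in which the phenoxide is far more nucleophilic than the carboxylate, any mixed anhydride is hydrolysed in the aqueous base, and the hindered pivalate should survive the short cold basic phase.

Step 3
Reactants: 5 4-methoxy-3-(pivaloyloxy)benzoic acid
Product: 6 4-methoxy-3-(pivaloyloxy)benzoyl chloride
Conditions: (COCl)2 (1.3 equiv), DMF (cat.), CH2Cl2, 0 °C → rt; evaporate, use crude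
Reagents that add atoms: oxalyl chloride, O=C(Cl)C(=O)Cl
Why: Vilsmeier-type (DMF-catalysed) conversion of a carboxylic acid into its acid chloride, to which the aryl pivalate and the methyl ether are inert.

Step 4
Reactants: 3 4-acetyl-2,6-dimethoxyphenyl pivalate; 6 4-methoxy-3-(pivaloyloxy)benzoyl chloride
Product: 8 1-[3,5-dimethoxy-4-(pivaloyloxy)phenyl]-3-[4-methoxy-3-(pivaloyloxy)phenyl]propane-1,3-dione, via lithium enolate 7 (not isolated)
Conditions: LiHMDS (2.2 equiv), THF, −78 °C, 45 min; 6 (1.0 equiv) in THF, −78 → 0 °C; sat. aq NH4Cl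
Reagents that add atoms: none
Why: Claisen-type C-acylation of a ketone lithium enolate by an aroyl chloride, in which the second equivalent of base holds the product as its lithium diketonate and so stops further acylation, while the hindered pivalates should not be attacked at −78 °C.

Step 5
Reactants: 8 1-[3,5-dimethoxy-4-(pivaloyloxy)phenyl]-3-[4-methoxy-3-(pivaloyloxy)phenyl]propane-1,3-dione
Product: 9 6,8-dimethoxy-2-[4-methoxy-3-(pivaloyloxy)phenyl]-4-oxo-4H-chromen-7-yl pivalate
Conditions: undivided cell, graphite anode, Pt cathode, n-Bu4NPF6 (0.1 M), HFIP/CH2Cl2 (4:1), constant current 5 mA cm−2, 2.2–2.5 F mol−1, rt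
Reagents that add atoms: none
Why: Proposed new method: one-electron oxidation at the anode should take place on the 3,5-dimethoxy-4-acyloxybenzoyl ring, the most electron-rich π-system, and HFIP stabilises the radical cation and loosens the hydrogen-bonded enol chelate, so that after rotation about the C3–C4 bond the oxygen on the B-ring-side carbonyl carbon (enol OH or keto C=O) can attack the ring carbon ortho to the acyl group, after which loss of a second electron and two protons rearomatises to the chromone while protons are reduced to H2 at the cathode. The closest known reaction type is the anodic dehydrogenative C–O cyclisation of arenes carrying a tethered oxygen nucleophile (biaryl-2-carboxylic acids to benzo[c]chromen-6-ones, anilides to benzoxazoles). Ring C closes as a six-membered ring by O1–C8a bond formation, endo to the C4a–C8a arene bond; attack through the central carbon C3 would give a four-membered ring and is excluded. No stereocentre is formed. The step needs closure on ring A and not on ring B: the attacked carbon of ring A is ortho to one methoxy group and para to the other, where the radical cation carries most positive charge, whereas both carbons ortho to the carbonyl on ring B are meta to its single methoxy group and that ring also bears the electron-withdrawing pivalate, and the two ortho carbons of ring A are equivalent, so no regioisomer can arise. The product is a vinylogous ester whose A ring is electron-poorer than that of 8, which should protect it from further oxidation.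

Step 6
Reactants: 9 6,8-dimethoxy-2-[4-methoxy-3-(pivaloyloxy)phenyl]-4-oxo-4H-chromen-7-yl pivalate
Product: 11 5-hydroxy-6,8-dimethoxy-2-[4-methoxy-3-(pivaloyloxy)phenyl]-4-oxo-4H-chromen-7-yl pivalate, via C5 trifluoroacetate 10 (not isolated)
Conditions: [RuCl2(p-cymene)]2 (5 mol %), PhI(OCOCF3)2 (1.5 equiv), TFA/TFAA (3:1), 70 °C; then aq NaHCO3, rt
Reagents that add atoms: [bis(trifluoroacetoxy)iodo]benzene, O=C(OI(OC(=O)C(F)(F)F)c1ccccc1)C(F)(F)F
Why: Ketone-directed Ru(II)-catalysed ortho C–H oxygenation, a reaction type established for flavones and aryl ketones, in which C4=O binds ruthenium, carboxylate-assisted metalation at the peri C5–H (the only A-ring C–H) gives a five-membered ruthenacycle, and oxidation by iodine(III) with C–O reductive elimination delivers the aryl trifluoroacetate, which is masked against over-oxidation until it is hydrolysed on work-up.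

Step 7
Reactants: 11 5-hydroxy-6,8-dimethoxy-2-[4-methoxy-3-(pivaloyloxy)phenyl]-4-oxo-4H-chromen-7-yl pivalate
Product: 12 acerosin [5,7-dihydroxy-2-(3-hydroxy-4-methoxyphenyl)-6,8-dimethoxy-4H-chromen-4-one]
Conditions: K2CO3 (4 equiv), degassed MeOH, Ar, rt → 40 °C; then 1 M HCl to pH 3
Reagents that add atoms: none
Why: Base-mediated methanolysis (transesterification) of two aryl pivalates, both activated phenyl esters (O7 is vinylogous to C4=O), under conditions that should leave the methyl ethers and the chromone untouched.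

**Compound list**

1 | acetosyringone | CC(=O)c1cc(OC)c(O)c(OC)c1 | starting material
2 | pivaloyl chloride | CC(C)(C)C(=O)Cl | starting material
3 | 4-acetyl-2,6-dimethoxyphenyl pivalate | CC(=O)c1cc(OC)c(OC(=O)C(C)(C)C)c(OC)c1 | intermediate
4 | isovanillic acid | COc1ccc(C(=O)O)cc1O | starting material
5 | 4-methoxy-3-(pivaloyloxy)benzoic acid | COc1ccc(C(=O)O)cc1OC(=O)C(C)(C)C | intermediate
6 | 4-methoxy-3-(pivaloyloxy)benzoyl chloride | COc1ccc(C(=O)Cl)cc1OC(=O)C(C)(C)C | intermediate
7 | lithium enolate of 3 [lithium 1-[3,5-dimethoxy-4-(pivaloyloxy)phenyl]ethen-1-olate] | [Li+].C=C([O-])c1cc(OC)c(OC(=O)C(C)(C)C)c(OC)c1 | intermediate (not isolated)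
8 | 1-[3,5-dimethoxy-4-(pivaloyloxy)phenyl]-3-[4-methoxy-3-(pivaloyloxy)phenyl]propane-1,3-dione | COc1ccc(C(=O)CC(=O)c2cc(OC)c(OC(=O)C(C)(C)C)c(OC)c2)cc1OC(=O)C(C)(C)C | intermediate
9 | 6,8-dimethoxy-2-[4-methoxy-3-(pivaloyloxy)phenyl]-4-oxo-4H-chromen-7-yl pivalate | COc1ccc(-c2cc(=O)c3cc(OC)c(OC(=O)C(C)(C)C)c(OC)c3o2)cc1OC(=O)C(C)(C)C | intermediate
10 | 6,8-dimethoxy-2-[4-methoxy-3-(pivaloyloxy)phenyl]-4-oxo-5-(trifluoroacetoxy)-4H-chromen-7-yl pivalate | COc1ccc(-c2cc(=O)c3c(OC(=O)C(F)(F)F)c(OC)c(OC(=O)C(C)(C)C)c(OC)c3o2)cc1OC(=O)C(C)(C)C | intermediate (not isolated)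
11 | 5-hydroxy-6,8-dimethoxy-2-[4-methoxy-3-(pivaloyloxy)phenyl]-4-oxo-4H-chromen-7-yl pivalate | COc1ccc(-c2cc(=O)c3c(O)c(OC)c(OC(=O)C(C)(C)C)c(OC)c3o2)cc1OC(=O)C(C)(C)C | intermediate
12 | acerosin | COc1ccc(-c2cc(=O)c3c(O)c(OC)c(O)c(OC)c3o2)cc1O | target

**Step count and risks**

Total step count: 7. Longest linear sequence: 6 steps (steps 2–7, from isovanillic acid).

Steps most likely to fail:

1. Step 5 (anodic O1–C8a closure). What may go wrong: the enolised diketone is oxidised at the central carbon and dimerises, or the radical cation oligomerises and passivates the anode, before the oxygen traps it; the electron-rich ring is over-oxidised. Fallback with known chemistry, from 3 back to 9: the same bond is made by copper-catalysed C–O coupling onto an aryl bromide. Ketone 3 is ring-brominated with NBS (MeCN, rt) at one of its two equivalent positions ortho to the acetyl group, which are ortho/para to the methoxy groups, to give 4-acetyl-3-bromo-2,6-dimethoxyphenyl pivalate F1. Its lithium enolate F2 (LiHMDS, THF, −78 °C) is acylated with 6 as in step 4 to give 1-[2-bromo-3,5-dimethoxy-4-(pivaloyloxy)phenyl]-3-[4-methoxy-3-(pivaloyloxy)phenyl]propane-1,3-dione F3. Ullmann-type intramolecular O-arylation of the diketonate (CuI 10 mol %, 1,10-phenanthroline 20 mol %, K2CO3, DMF, 90 °C) should then close the pyranone and give 9.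

2. Step 6 (C5–H hydroxylation). What may go wrong: cyclometalation at the peri C5–H is slowed by the flanking C6 methoxy group, and the iodine(III) reagent meanwhile oxidises the anisole-type B ring or demethylates oxidatively towards a 5,8-quinone. Fallback, from 3 back to 11: the oxygen is put in on the simple aryl ketone before the pyranone exists, and the anodic closure of step 5 then uses the one remaining ortho C–H. Ketone 3 is hydroxylated ortho to the acetyl group under the Ru/PhI(OCOCF3)2/TFA–TFAA conditions; 4-acetyl-2,6-dimethoxy-3-(trifluoroacetoxy)phenyl pivalate F4 forms in the flask and is hydrolysed on work-up to 4-acetyl-3-hydroxy-2,6-dimethoxyphenyl pivalate F5. O-Methylation (MeI, K2CO3, acetone, reflux) gives 4-acetyl-2,3,6-trimethoxyphenyl pivalate F6. Its lithium enolate F7 (LiHMDS, THF, −78 °C) is acylated with 6 to give 1-[2,3,5-trimethoxy-4-(pivaloyloxy)phenyl]-3-[4-methoxy-3-(pivaloyloxy)phenyl]propane-1,3-dione F8. Electrolysis as in step 5 should close O1–C8a at the single free ortho carbon, still ortho and para to methoxy groups, and give 5,6,8-trimethoxy-2-[4-methoxy-3-(pivaloyloxy)phenyl]-4-oxo-4H-chromen-7-yl pivalate F9. BCl3 (CH2Cl2, −78 → 0 °C) should then cleave only the C5 methyl ether, which is chelated peri to C4=O, and give 11.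

3. Step 4 (enolate acylation). What may go wrong: O-acylation of the enolate to an enol ester, a second acylation at the central carbon, or acyl transfer from an aryl pivalate to the enolate. Fallback, from 3 and 6 back to 8: aldol addition followed by oxidation replaces the acylation. Acid chloride 6 is reduced with LiAlH(O-t-Bu)3 (THF, −78 °C) to 5-formyl-2-methoxyphenyl pivalate F10. Lithium enolate 7 is added to it (THF, −78 °C, cold quench) to give racemic 3-hydroxy-1-[3,5-dimethoxy-4-(pivaloyloxy)phenyl]-3-[4-methoxy-3-(pivaloyloxy)phenyl]propan-1-one F11. Oxidation of the secondary alcohol with Dess–Martin periodinane (CH2Cl2, rt) should then give diketone 8.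

**Further compounds**

F1 | step 5 | 4-acetyl-3-bromo-2,6-dimethoxyphenyl pivalate | CC(=O)c1cc(OC)c(OC(=O)C(C)(C)C)c(OC)c1Br
F2 | step 5 | lithium enolate of F1 | [Li+].C=C([O-])c1cc(OC)c(OC(=O)C(C)(C)C)c(OC)c1Br
F3 | step 5 | 1-[2-bromo-3,5-dimethoxy-4-(pivaloyloxy)phenyl]-3-[4-methoxy-3-(pivaloyloxy)phenyl]propane-1,3-dione | COc1ccc(C(=O)CC(=O)c2cc(OC)c(OC(=O)C(C)(C)C)c(OC)c2Br)cc1OC(=O)C(C)(C)C
F4 | step 6 | 4-acetyl-2,6-dimethoxy-3-(trifluoroacetoxy)phenyl pivalate | CC(=O)c1cc(OC)c(OC(=O)C(C)(C)C)c(OC)c1OC(=O)C(F)(F)F
F5 | step 6 | 4-acetyl-3-hydroxy-2,6-dimethoxyphenyl pivalate | CC(=O)c1cc(OC)c(OC(=O)C(C)(C)C)c(OC)c1O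
F6 | step 6 | 4-acetyl-2,3,6-trimethoxyphenyl pivalate | CC(=O)c1cc(OC)c(OC(=O)C(C)(C)C)c(OC)c1OC
F7 | step 6 | lithium enolate of F6 | [Li+].C=C([O-])c1cc(OC)c(OC(=O)C(C)(C)C)c(OC)c1OC
F8 | step 6 | 1-[2,3,5-trimethoxy-4-(pivaloyloxy)phenyl]-3-[4-methoxy-3-(pivaloyloxy)phenyl]propane-1,3-dione | COc1ccc(C(=O)CC(=O)c2cc(OC)c(OC(=O)C(C)(C)C)c(OC)c2OC)cc1OC(=O)C(C)(C)C
F9 | step 6 | 5,6,8-trimethoxy-2-[4-methoxy-3-(pivaloyloxy)phenyl]-4-oxo-4H-chromen-7-yl pivalate | COc1ccc(-c2cc(=O)c3c(OC)c(OC)c(OC(=O)C(C)(C)C)c(OC)c3o2)cc1OC(=O)C(C)(C)C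
F10 | step 4 | 5-formyl-2-methoxyphenyl pivalate | COc1ccc(C=O)cc1OC(=O)C(C)(C)C
F11 | step 4 | 3-hydroxy-1-[3,5-dimethoxy-4-(pivaloyloxy)phenyl]-3-[4-methoxy-3-(pivaloyloxy)phenyl]propan-1-one (racemic) | COc1ccc(C(O)CC(=O)c2cc(OC)c(OC(=O)C(C)(C)C)c(OC)c2)cc1OC(=O)C(C)(C)C
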